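- Over 15 d I must foresee what the flask holds, charged with 0.17 M of solid substrate and 0.170 M of reagent.

| flask | solid substrate | reagent | remark | time |
|---|---|---|---|---|
| gamma | 0.24 M | 0.17 M | run made earlier |  |
| zeta | 0.37 M | 0.17 M | run made earlier |  |
| eta | 0.17 M | 0.085 M | run made earlier |  |
| flask | 0.17 M | 0.170 M |  | 15 d |

| run | time / d | target / % | isomer of the product / % |
|---|---|---|---|
| gamma | 1.67 | 50.8 | 20.5 |
| gamma | 3.00 | 50.4 | 20.2 |
| gamma | 5.00 | 50.4 | 20.5 |
| gamma | 6.00 | 50.6 | 20.1 |
| gamma | 8.00 | 50.3 | 20.1 |
| gamma | 10.0 | 50.7 | 20.0 |
| zeta | 0.625 | 32.1 | 12.5 |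
| zeta | 1.67 | 32.9 | 13.0 |
| zeta | 3.00 | 33.2 | 13.2 |
| zeta | 5.00 | 32.7 | 12.9 |
| zeta | 6.00 | 32.5 | 12.4 |
| zeta | 10.0 | 33.2 | 13.1 |
| eta | 0.833 | 36.1 | 14.9 |
| eta | 2.50 | 35.6 | 14.2 |
| eta | 4.00 | 35.5 | 14.4 |
| eta | 6.00 | 35.9 | 14.3 |
| eta | 10.0 | 35.9 | 14.5 |

(readings scatter by 0.3 percentage points)

- solid, in amounts per volume of the solution: solid substrate
- at the start none of the solid substrate is in solution
- what has only dissolved of solid substrate counts as not reacted
- the reaction counts as stopped when no species that holds the solid substrate changes by six tenths of a point or more over the second half of the time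

- the state of affairs at 15 d: stopped, and by what, or still going (for what has run out or reacted, a solid counts together with what of it has only dissolved) (forward and back rates have come level / all of the solid substrate has reacted / it is still moving)
- target at 15 d, in percent of the solid substrate charged
- isomer of the product at 15 d, in percent of the solid substrate charged

- The fastest rung comes first: at 0.625 d the zeta run shows 32.1% target and 12.5% isomer, and at 10.0 d it shows 33.2% and 13.1%, so its target stands within 1.1 percentage points of the last reading at a time far shorter than 15 d.
- The split looks flat in the readings; pooling the last readings of gamma, zeta and eta, I read a target share of 71.6% of the products.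
- The plateau height gives my rule, the reagent ceiling: reagent charged divided by solid substrate charged, capped at the whole charge, which makes reagent the limiting reagent below that cap. Gamma reads 70.7% against 70.8%, zeta 46.3% against 45.9%, and eta 50.4% against 50.0%.
- The slowest rung I expect is the tail of this equimolar flask, where both partners thin together; gamma, zeta and eta each charge less reagent than solid substrate, so they are not equimolar.
- For this flask the ceiling is 100%, so, taking that tail as small, I commit to 71.6% target and 28.4% isomer.
- The forecast says all of the solid substrate has reacted, with target 71.2% (69.5% to 72%) and isomer 28.5% (27.5% to 29.3%), on the ground that “In every run the products equal the reagent charged”; its target lies a little under mine.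
- The flask gives all of the solid substrate has reacted: target 71.4%, isomer 28.6%, solid substrate 0%, starting material 0.0330%, and reagent 0.033% of its charge.

    target ⇌ isomer of the product (K = 0.400, k = 0.395 h⁻¹)
    solid substrate ⇌ starting material, rate k2*(cs2 - [starting material]) while solid is left; crystals form when [starting material] > cs2 (solubility = 46.0 mM, k = 0.396 h⁻¹)
    starting material + reagent → target (k = 3.67 L mol⁻¹ h⁻¹)
    intermediate A ⇌ intermediate B (K = 0.990, k = 0.511 h⁻¹)
    intermediate A → intermediate C (k = 1.81 h⁻¹)
    starting material + reagent → intermediate A (k = 47.1 L mol⁻¹ h⁻¹)
    intermediate C → target (k = 3.58 h⁻¹)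

- The products of this flask reach >99.9% against the ceiling of 100%. Their split comes mainly from the back reaction of isomer to target: the run without that step puts the isomer at >99.9% instead of 28.6%, and the relaxation half-life of target and isomer by this step, 0.501 h, is far shorter than 15 d. The neighbour with 0.43 M of solid substrate has a ceiling of 39.5%, which with my share makes 28.3% target; it holds 28.2% target, 11.3% isomer and 0% reagent.

The readings come from a simulation for substances that don't exist.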